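**Retrosynthetic overview**
- Last step: one-pot removal of four O-methyl groups (three aryl ethers and the ester) from fully methylated siphulin methyl ester.
- Key disconnection: the bond between chromone C2 and the benzylic CH2. C2 is the acyl-level carbon of the masked 1,3-diketone and is used as a nucleophile (C2-zincated chromone, an alpha-metalated enol ether acting as an acyl anion equivalent) against an electrophilic benzylic bromide.
- Electrophile: methyl 2-(bromomethyl)-4,6-dimethoxybenzoate, one radical bromination from commercial methyl 2,4-dimethoxy-6-methylbenzoate.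
- Nucleophile precursor: 5-heptyl-7-methoxychromone, two steps from commercial 5-heptylresorcinol (C-acetylation, then amide-acetal condensation and cyclisation with O-methylation in the same pot).
- Ring order: both benzene rings are bought; the only ring made is the 4-pyranone (step 2), closed before the key coupling.

Assumption: siphulin has no stereocentre or stereogenic axis, so "single enantiomer" is read as the one achiral structure given and no stereocontrol is needed.

**Route**

Step 1
Reactants: 1 5-heptylresorcinol (5-heptylbenzene-1,3-diol)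
Product: 2 1-(2-heptyl-4,6-dihydroxyphenyl)ethan-1-one
Conditions: AcOH (1.2 equiv), BF3·OEt2 (3 equiv), 90 °C, 2 h; then H2O
Reagents that add atoms: acetic acid, CC(=O)O
Why: Friedel–Crafts (Nencki-type) C-acylation in which BF3-activated acetic acid attacks the ring carbon ortho to one hydroxyl, para to the other and next to the heptyl chain (the site favoured in 5-alkylresorcinols such as orcinol and olivetol over the crowded carbon between the two hydroxyls), and the ortho-hydroxy ketone is held as a boron chelate that stops a second acylation; no stereocentre is formed.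

Step 2
Reactants: 2 1-(2-heptyl-4,6-dihydroxyphenyl)ethan-1-one
Product: 4 5-heptyl-7-methoxy-4H-chromen-4-one, via enaminone 3 (not isolated)
Conditions: DMF-DMA (5 equiv), toluene, 110 °C, 12 h; evaporate; then conc. HCl, CH2Cl2, 40 °C, 2 h
Reagents that add atoms: N,N-dimethylformamide dimethyl acetal (DMF-DMA), COC(OC)N(C)C
Why: Enaminone chromone synthesis in which the acetyl methyl condenses with the amide acetal, the free para-hydroxyl is O-methylated by the same reagent (the phenol protonates the acetal and the methoxymethyleneiminium ion methylates the phenoxide, while the hydrogen-bonded ortho-hydroxyl is spared), and acid then drives oxa-Michael addition of the ortho-hydroxyl with loss of dimethylamine to close the 4-pyranone ring.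

Step 3
Reactants: 5 methyl 2,4-dimethoxy-6-methylbenzoate
Product: 6 methyl 2-(bromomethyl)-4,6-dimethoxybenzoate
Conditions: NBS (1.05 equiv), AIBN (5 mol%), PhCF3, 85 °C, visible light, 1–2 h
Reagents that add atoms: N-bromosuccinimide (NBS), O=C1CCC(=O)N1Br
Why: Wohl–Ziegler radical bromination of the benzylic methyl group, run in a non-polar solvent with radical initiation and no acid so that the chain process outruns electrophilic bromination of the dimethoxy ring.

Step 4
Reactants: 4 5-heptyl-7-methoxy-4H-chromen-4-one, 6 methyl 2-(bromomethyl)-4,6-dimethoxybenzoate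
Product: 8 methyl 2-[(5-heptyl-7-methoxy-4-oxo-4H-chromen-2-yl)methyl]-4,6-dimethoxybenzoate, via chromon-2-ylzinc chloride 7 (not isolated)
Conditions: 4, TMPZnCl·LiCl (1.15 equiv; TMP = 2,2,6,6-tetramethylpiperidin-1-yl), THF, 25 °C, 1 h; then cannulate into 6 (1.2 equiv), Pd(OAc)2 (2 mol%), SPhos (4 mol%), THF, 25 → 50 °C, 3 h
Reagents that add atoms: none
Why: C–H zincation followed by Negishi cross-coupling: the C2–H of the chromone (alpha to the ring oxygen, beta to the carbonyl) is the most acidic and is removed by the mild zinc amide without a carbonyl-bound Lewis acid and without ring opening, giving an alpha-zincated enol ether that serves as an acyl anion equivalent of the C2 carbonyl-level carbon, and zerovalent palladium (formed in situ) joins it to the electrophilic benzylic carbon by oxidative addition, transmetalation and reductive elimination while the hindered ester is inert to the organozinc.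

Step 5
Reactants: 8 methyl 2-[(5-heptyl-7-methoxy-4-oxo-4H-chromen-2-yl)methyl]-4,6-dimethoxybenzoate
Product: 9 siphulin (2-[(5-heptyl-7-hydroxy-4-oxo-4H-chromen-2-yl)methyl]-4,6-dihydroxybenzoic acid)
Conditions: BBr3 (10 equiv), CH2Cl2, −78 → 25 °C, 16 h; then H2O, 0 °C
Reagents that add atoms: none
Why: Lewis-acid dealkylation in which BBr3 complexes each oxygen and bromide removes the methyl groups by SN2, the ester methyl being lost from the boron chelate formed with the neighbouring phenoxide, while room temperature and a cold quench avoid decarboxylation of the resorcylic acid and the chromone is untouched; no stereocentre is present.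

**Compound list**
1 | 5-heptylresorcinol (5-heptylbenzene-1,3-diol) | CCCCCCCc1cc(O)cc(O)c1 | starting material
2 | 1-(2-heptyl-4,6-dihydroxyphenyl)ethan-1-one | CCCCCCCc1cc(O)cc(O)c1C(C)=O | intermediate
3 | (E)-3-(dimethylamino)-1-(2-heptyl-6-hydroxy-4-methoxyphenyl)prop-2-en-1-one (enaminone) | CCCCCCCc1cc(OC)cc(O)c1C(=O)/C=C/N(C)C | intermediate
4 | 5-heptyl-7-methoxy-4H-chromen-4-one | CCCCCCCc1cc(OC)cc2occc(=O)c12 | intermediate
5 | methyl 2,4-dimethoxy-6-methylbenzoate | COC(=O)c1c(C)cc(OC)cc1OC | starting material
6 | methyl 2-(bromomethyl)-4,6-dimethoxybenzoate | COC(=O)c1c(CBr)cc(OC)cc1OC | intermediate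
7 | (5-heptyl-7-methoxy-4-oxo-4H-chromen-2-yl)zinc chloride (LiCl complex) | CCCCCCCc1cc(OC)cc2oc([Zn]Cl)cc(=O)c12 | intermediate
8 | methyl 2-[(5-heptyl-7-methoxy-4-oxo-4H-chromen-2-yl)methyl]-4,6-dimethoxybenzoate | CCCCCCCc1cc(OC)cc2oc(Cc3cc(OC)cc(OC)c3C(=O)OC)cc(=O)c12 | intermediate
9 | siphulin, 2-[(5-heptyl-7-hydroxy-4-oxo-4H-chromen-2-yl)methyl]-4,6-dihydroxybenzoic acid | CCCCCCCc1cc(O)cc2oc(Cc3cc(O)cc(O)c3C(=O)O)cc(=O)c12 | target

**Count**
Total steps: 5. Longest linear sequence: 4 steps (1 → 2 → 4 → 8 → 9).

**Steps most likely to fail, with fallbacks**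

Step 4 (key coupling). The risks are zincation at C3 instead of C2, homocoupling of the benzylic bromide, and proton transfer from the acidic CH2 of product 8 to the zinc reagent. The fallback sets out from 6, uses zinc reagent 7 made from 4 as before, and comes back to the route at 9. Bromide 6 is oxidised with 4-methylmorpholine N-oxide in MeCN at 25 °C to methyl 2-formyl-4,6-dimethoxybenzoate F1. Zinc reagent 7 is added to this aldehyde in THF with MgCl2 at 0 → 25 °C, giving the zinc alkoxide of methyl 2-[(5-heptyl-7-methoxy-4-oxo-4H-chromen-2-yl)(hydroxy)methyl]-4,6-dimethoxybenzoate F2. This closes onto the neighbouring ester to the racemic phthalide 3-(5-heptyl-7-methoxy-4-oxo-4H-chromen-2-yl)-5,7-dimethoxy-2-benzofuran-1(3H)-one F3. Zn dust in AcOH at 25–50 °C cleaves its benzylic C–O bond (gamma to the chromone carbonyl) and removes the stereocentre, giving 2-[(5-heptyl-7-methoxy-4-oxo-4H-chromen-2-yl)methyl]-4,6-dimethoxybenzoic acid F4. BBr3 in CH2Cl2 then only has to cleave three aryl methyl ethers to reach 9. The masked acyl anion is kept, but the bond is made by carbonyl addition instead of cross-coupling.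

Step 5 (global demethylation). The risks are incomplete cleavage of the hindered methyl ester and decarboxylation if forcing conditions are needed. The fallback changes the ester, sets out from 5 and comes back at 9. Ester 5 is saponified (KOH, aqueous DMSO, 80 °C; then aq. HCl) to 2,4-dimethoxy-6-methylbenzoic acid F5. O-alkylation with tert-butyl 2,2,2-trichloroacetimidate (BF3·OEt2 cat., CH2Cl2/cyclohexane, 25 °C) gives tert-butyl 2,4-dimethoxy-6-methylbenzoate F6. Bromination as in step 3 gives tert-butyl 2-(bromomethyl)-4,6-dimethoxybenzoate F7. Coupling with zinc reagent 7 (from 4) as in step 4 gives tert-butyl 2-[(5-heptyl-7-methoxy-4-oxo-4H-chromen-2-yl)methyl]-4,6-dimethoxybenzoate F8. BBr3 removes the tert-butyl group already at −78 °C and the three methyl ethers on warming, giving 9.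

Step 3 (benzylic bromination). The risk is competing bromination of the electron-rich ring. The fallback replaces the radical process by an anionic one, sets out from 5 and comes back at 6. Ester 5 is deprotonated at the benzylic methyl group with LiN(iPr)2 in THF at −78 °C to [2-(methoxycarbonyl)-3,5-dimethoxyphenyl]methyllithium F9. This solution is transferred by cannula into 1,2-dibromo-1,1,2,2-tetrachloroethane in THF at −78 °C (inverse addition, to keep the product away from the anion), giving 6.

**Further compounds**
F1 | step 4 | methyl 2-formyl-4,6-dimethoxybenzoate | COC(=O)c1c(C=O)cc(OC)cc1OC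
F2 | step 4 | zinc alkoxide of methyl 2-[(5-heptyl-7-methoxy-4-oxo-4H-chromen-2-yl)(hydroxy)methyl]-4,6-dimethoxybenzoate (racemic) | CCCCCCCc1cc(OC)cc2oc(C(O[Zn]Cl)c3cc(OC)cc(OC)c3C(=O)OC)cc(=O)c12
F3 | step 4 | 3-(5-heptyl-7-methoxy-4-oxo-4H-chromen-2-yl)-5,7-dimethoxy-2-benzofuran-1(3H)-one (racemic) | CCCCCCCc1cc(OC)cc2oc(C3OC(=O)c4c(OC)cc(OC)cc34)cc(=O)c12
F4 | step 4 | 2-[(5-heptyl-7-methoxy-4-oxo-4H-chromen-2-yl)methyl]-4,6-dimethoxybenzoic acid | CCCCCCCc1cc(OC)cc2oc(Cc3cc(OC)cc(OC)c3C(=O)O)cc(=O)c12
F5 | step 5 | 2,4-dimethoxy-6-methylbenzoic acid | Cc1cc(OC)cc(OC)c1C(=O)O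
F6 | step 5 | tert-butyl 2,4-dimethoxy-6-methylbenzoate | Cc1cc(OC)cc(OC)c1C(=O)OC(C)(C)C
F7 | step 5 | tert-butyl 2-(bromomethyl)-4,6-dimethoxybenzoate | BrCc1cc(OC)cc(OC)c1C(=O)OC(C)(C)C
F8 | step 5 | tert-butyl 2-[(5-heptyl-7-methoxy-4-oxo-4H-chromen-2-yl)methyl]-4,6-dimethoxybenzoate | CCCCCCCc1cc(OC)cc2oc(Cc3cc(OC)cc(OC)c3C(=O)OC(C)(C)C)cc(=O)c12
F9 | step 3 | [2-(methoxycarbonyl)-3,5-dimethoxyphenyl]methyllithium | [Li]Cc1cc(OC)cc(OC)c1C(=O)OC
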